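**Assumption:** the hemiketal centre C3 equilibrates through the ring-opened keto acid, so its (3R) configuration (3-OH trans to 4-CH3) is reached under thermodynamic control and only C4 has to be set by the route.

## Retrosynthetic overview

1. Last bond: the side-chain ester C–O, made by carboxylate SN2 of 2,4-dihydroxy-3,5,6-trimethylbenzoic acid (three steps from cheap methyl atrarate) on a 3-(chloromethyl) lactol.
2. Key step: the benzene ring and the lactol ring of that chloromethyl lactol are made in one pot by Diels–Alder/aromatisation/ketal unmasking/lactolisation of a Brassard-type diene (C5–C8, from methyl 3-oxopentanoate) with a chiral 2-ynoic acid (C1, C8a, C4a, C4, C3, CH2Cl).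
3. C4 comes from (S)-but-3-yn-2-ol by anti-SN2' stannylation and anti-SE2' capture of a chloro-orthoacetate cation; this gives the C3 ketone directly as a non-enolisable ketal next to the alkyne.
4. Ring order: the trimethylresorcylate ring is bought as an arene; the benzene ring of the isochromanone forms first and the lactol ring closes in the same operation.

## Route

Step 1
Reactants: 1 methyl 3-oxopentanoate
Product: 2 methyl (E)-3-methoxypent-2-enoate
Conditions: HC(OMe)3, conc. H2SO4 (cat.), rt, 24 h; then distil from cat. TsOH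
Reagents that add atoms: trimethyl orthoformate, COC(OC)OC
Why: acid-catalysed ketalisation followed by loss of methanol gives the conjugated β-methoxy enoate, as in the standard preparation of methyl 3-methoxycrotonate.

Step 2
Reactants: 2 methyl (E)-3-methoxypent-2-enoate
Product: 3 1,3-dimethoxy-1-(trimethylsilyloxy)penta-1,3-diene (mixture of geometric isomers, used as such)
Conditions: LDA, THF, −78 °C; TMSCl, −78 → 0 °C; pentane, filter, distil
Reagents that add atoms: chlorotrimethylsilane, C[Si](C)(C)Cl
Why: vinylogous (γ) deprotonation and O-silylation of the dienolate give the Brassard-type silyl ketene acetal diene.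

Step 3
Reactants: 4 (S)-but-3-yn-2-ol
Product: 5 (S)-but-3-yn-2-yl methanesulfonate
Conditions: MsCl, Et3N, CH2Cl2, −78 → 0 °C
Reagents that add atoms: methanesulfonyl chloride, CS(=O)(=O)Cl
Why: O-sulfonylation does not touch the stereocentre and gives the propargylic leaving group.

Step 4
Reactants: 5 (S)-but-3-yn-2-yl methanesulfonate
Product: 6 (aR)-tributyl(buta-1,2-dien-1-yl)stannane
Conditions: Bu3SnH, LDA, THF, 0 °C; CuBr·SMe2 (1 eq), −78 °C; then 5, −78 °C
Reagents that add atoms: tributyltin hydride (used as Bu3SnLi), CCCC[SnH](CCCC)CCCC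
Why: Marshall stannylcuprate displacement goes anti-SN2', so the central chirality of 5 becomes the (aR) axial chirality of the allene.

Step 5
Reactants: 6 (aR)-tributyl(buta-1,2-dien-1-yl)stannane; 7 2-chloro-1,1,1-trimethoxyethane
Product: 8 (S)-5-chloro-4,4-dimethoxy-3-methylpent-1-yne
Conditions: TMSOTf (15 mol%), CH2Cl2, 4 Å MS, −78 → −30 °C; Et3N, then aq. NaHCO3
Reagents that add atoms: none
Why: Proposed new method: the Lewis acid ionises orthoester 7 to the 2-chloro-1,1-dimethoxyethylium ion, which the γ-carbon of 6 attacks anti to tin (SE2'), so anti-SN2' plus anti-SE2' gives net retention and the (S) propargylic centre with the ketone already masked as a non-enolisable ketal; the closest known reactions are Marshall's BF3-promoted SE2' additions of chiral allenylstannanes to aldehydes and acetals and the Lewis-acid allylation of orthoesters (Sakurai type).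

Step 6
Reactants: 8 (S)-5-chloro-4,4-dimethoxy-3-methylpent-1-yne
Product: 9 (S)-6-chloro-5,5-dimethoxy-4-methylhex-2-ynoic acid
Conditions: n-BuLi (1.05 eq), THF, −78 °C; CO2 (g), −78 → −20 °C; 1 M HCl to pH 3, 0 °C
Reagents that add atoms: carbon dioxide, O=C=O
Why: carboxylation of the lithium acetylide leaves the neopentyl-type chloride, the ketal and the much less acidic propargylic C–H (the stereocentre) untouched.

Step 7
Reactants: 9 (S)-6-chloro-5,5-dimethoxy-4-methylhex-2-ynoic acid; 3 1,3-dimethoxy-1-(trimethylsilyloxy)penta-1,3-diene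
Product: 14 (3R,4S)-3-(chloromethyl)-3,8-dihydroxy-6-methoxy-4,5-dimethylisochroman-1-one, via silyl ynoate 10 (not isolated), via cyclohexadiene adduct 11 (not isolated), via aryl ketal acid 12 (not isolated), via keto acid 13 (not isolated)
Conditions: BSA (1.1 eq), toluene, rt; 3 (3 eq), 110 °C, sealed tube, 36 h; then 2 M HCl/THF (1:3), rt → 40 °C
Reagents that add atoms: water, O
Why: a Brassard-type Diels–Alder benzannulation (nucleophilic CHMe terminus of 3 to the β-carbon of the ynoate, ketene-acetal carbon to the α-carbon) followed by loss of MeOH builds the fully substituted salicylic acid, and the same acid treatment unmasks the ketone, which the ortho carboxyl captures as the lactol; C4 is carried from 9 and C3 settles thermodynamically (anomeric OH trans to the pseudo-axial 4-CH3, which avoids the 5-CH3).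

Step 8
Reactants: 15 methyl 2,4-dihydroxy-3,6-dimethylbenzoate (methyl atrarate)
Product: 16 methyl 5-formyl-2,4-dihydroxy-3,6-dimethylbenzoate
Conditions: Cl2CHOMe, TiCl4, CH2Cl2, −10 → 0 °C; aq. HCl
Reagents that add atoms: dichloromethyl methyl ether, COC(Cl)Cl; water, O
Why: Rieche formylation goes to the only free ring position, which is ortho and para to the two hydroxyl groups.

Step 9
Reactants: 16 methyl 5-formyl-2,4-dihydroxy-3,6-dimethylbenzoate
Product: 17 methyl 2,4-dihydroxy-3,5,6-trimethylbenzoate
Conditions: H2 (3 atm), 10% Pd/C, AcOH, rt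
Reagents that add atoms: none
Why: hydrogenolysis of an ortho/para-hydroxybenzaldehyde through the benzylic alcohol gives the aryl methyl group.

Step 10
Reactants: 17 methyl 2,4-dihydroxy-3,5,6-trimethylbenzoate
Product: 18 2,4-dihydroxy-3,5,6-trimethylbenzoic acid
Conditions: KOH (10 eq), DMSO/H2O (4:1), 80 °C, Ar; then 2 M HCl to pH 2, 0 °C
Reagents that add atoms: potassium hydroxide, [K+].[OH-]
Why: saponification of the hindered salicylate under argon, with cold acidification to avoid decarboxylation of the β-resorcylic acid.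

Step 11
Reactants: 14 (3R,4S)-3-(chloromethyl)-3,8-dihydroxy-6-methoxy-4,5-dimethylisochroman-1-one; 18 2,4-dihydroxy-3,5,6-trimethylbenzoic acid
Product: 20 [(3R,4S)-3,8-dihydroxy-6-methoxy-4,5-dimethyl-1-oxoisochroman-3-yl]methyl 2,4-dihydroxy-3,5,6-trimethylbenzoate, via open keto acid ester 19 (not isolated)
Conditions: 18 (2 eq), KHCO3 (2 eq), DMF, rt, 15 min; then 14, NaI (10 mol%), 0 °C → rt; pH 4 buffer work-up
Reagents that add atoms: none
Why: phenacyl-type ester formation, in which the carboxylate of 18 (phenols stay protonated with bicarbonate) displaces chloride from the ring-opened α-chloroketone tautomer 13 of the lactol, and the product recloses to the thermodynamic (3R) hemiketal without touching C4.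

## Compound list

1 | methyl 3-oxopentanoate | CCC(=O)CC(=O)OC | starting material
2 | methyl (E)-3-methoxypent-2-enoate | CC/C(OC)=C\C(=O)OC | intermediate
3 | 1,3-dimethoxy-1-(trimethylsilyloxy)penta-1,3-diene (isomer mixture) | CC=C(OC)C=C(OC)O[Si](C)(C)C | intermediate
4 | (S)-but-3-yn-2-ol | C[C@H](O)C#C | starting material
5 | (S)-but-3-yn-2-yl methanesulfonate | C[C@H](OS(C)(=O)=O)C#C | intermediate
6 | (aR)-tributyl(buta-1,2-dien-1-yl)stannane | CC=[C@]=C[Sn](CCCC)(CCCC)CCCC | intermediate
7 | 2-chloro-1,1,1-trimethoxyethane | COC(CCl)(OC)OC | starting material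
8 | (S)-5-chloro-4,4-dimethoxy-3-methylpent-1-yne | C#C[C@H](C)C(OC)(OC)CCl | intermediate
9 | (S)-6-chloro-5,5-dimethoxy-4-methylhex-2-ynoic acid | OC(=O)C#C[C@H](C)C(OC)(OC)CCl | intermediate
10 | trimethylsilyl (S)-6-chloro-5,5-dimethoxy-4-methylhex-2-ynoate | C[Si](C)(C)OC(=O)C#C[C@H](C)C(OC)(OC)CCl | intermediate (not isolated)
11 | trimethylsilyl 2-[(2S)-4-chloro-3,3-dimethoxybutan-2-yl]-4,6-dimethoxy-3-methyl-6-(trimethylsilyloxy)cyclohexa-1,4-diene-1-carboxylate (ring centres as mixture) | C[Si](C)(C)OC(=O)C1=C([C@H](C)C(OC)(OC)CCl)C(C)C(OC)=CC1(OC)O[Si](C)(C)C | intermediate (not isolated)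
12 | 2-[(2S)-4-chloro-3,3-dimethoxybutan-2-yl]-6-hydroxy-4-methoxy-3-methylbenzoic acid | COc1cc(O)c(C(=O)O)c([C@H](C)C(OC)(OC)CCl)c1C | intermediate (not isolated)
13 | 2-[(2S)-4-chloro-3-oxobutan-2-yl]-6-hydroxy-4-methoxy-3-methylbenzoic acid | COc1cc(O)c(C(=O)O)c([C@H](C)C(=O)CCl)c1C | intermediate (not isolated)
14 | (3R,4S)-3-(chloromethyl)-3,8-dihydroxy-6-methoxy-4,5-dimethylisochroman-1-one | COc1cc(O)c2c(c1C)[C@H](C)[C@](O)(CCl)OC2=O | intermediate
15 | methyl 2,4-dihydroxy-3,6-dimethylbenzoate | COC(=O)c1c(C)cc(O)c(C)c1O | starting material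
16 | methyl 5-formyl-2,4-dihydroxy-3,6-dimethylbenzoate | COC(=O)c1c(C)c(C=O)c(O)c(C)c1O | intermediate
17 | methyl 2,4-dihydroxy-3,5,6-trimethylbenzoate | COC(=O)c1c(C)c(C)c(O)c(C)c1O | intermediate
18 | 2,4-dihydroxy-3,5,6-trimethylbenzoic acid | OC(=O)c1c(C)c(C)c(O)c(C)c1O | intermediate
19 | 2-[(2S)-4-(2,4-dihydroxy-3,5,6-trimethylbenzoyloxy)-3-oxobutan-2-yl]-6-hydroxy-4-methoxy-3-methylbenzoic acid | COc1cc(O)c(C(=O)O)c([C@H](C)C(=O)COC(=O)c2c(C)c(C)c(O)c(C)c2O)c1C | intermediate (not isolated)
20 | [(3R,4S)-3,8-dihydroxy-6-methoxy-4,5-dimethyl-1-oxoisochroman-3-yl]methyl 2,4-dihydroxy-3,5,6-trimethylbenzoate | COc1cc(O)c2c(c1C)[C@H](C)[C@](O)(COC(=O)c1c(C)c(C)c(O)c(C)c1O)OC2=O | target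

## Step count and risks

Total step count: 11. Longest linear sequence: 6 (steps 3, 4, 5, 6, 7, 11, from (S)-but-3-yn-2-ol).

Steps most likely to fail:

1. Step 5 (orthoester SE2', untested; the cation may collapse to methyl chloroacetate or the ketal may react twice). The fallback sets out from 6 and comes back at 8. Allenylstannane 6 is added to anhydrous chloroacetaldehyde with BF3·OEt2 at −78 °C (known Marshall syn-selective SE2' addition) to give (2R,3S)-1-chloro-3-methylpent-4-yn-2-ol F1. Buffered Dess–Martin oxidation at 0 °C gives (S)-1-chloro-3-methylpent-4-yn-2-one F2, which is ketalised at once under Noyori conditions (MeOTMS, cat. TMSOTf, CH2Cl2, −78 °C) to 8 before the labile α-alkynyl ketone can enolise.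

2. Step 7 (hindered Diels–Alder between a 4-methyl diene and a β-branched ynoate; acid stage must not epimerise C4 or dehydrate to the isocoumarin). The fallback sets out from 8 and comes back at 12. The lithium acetylide of 8 is formylated with DMF to the far more reactive dienophile (S)-6-chloro-5,5-dimethoxy-4-methylhex-2-ynal F3. Cycloaddition with 3 at 0–25 °C and mild acid (PPTS) aromatisation give 2-[(2S)-4-chloro-3,3-dimethoxybutan-2-yl]-6-hydroxy-4-methoxy-3-methylbenzaldehyde F4. Pinnick oxidation (NaClO2, NaH2PO4, 2-methyl-2-butene) then gives 12, which closes to 14 in the HCl/THF stage of step 7.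

3. Step 11 (the substrate's own carboxylate can close a seven-membered keto lactone, and base can erode C4). The fallback sets out from 9 and comes back at 19. Acid 9 is allylated (allyl bromide, KHCO3, DMF) to prop-2-en-1-yl (S)-6-chloro-5,5-dimethoxy-4-methylhex-2-ynoate F5. Diels–Alder with 3 and the HCl/THF treatment give the open-chain prop-2-en-1-yl 2-[(2S)-4-chloro-3-oxobutan-2-yl]-6-hydroxy-4-methoxy-3-methylbenzoate F6, in which no internal carboxylate competes. The potassium salt of 18 in DMF at 0 °C displaces chloride to give prop-2-en-1-yl 2-[(2S)-4-(2,4-dihydroxy-3,5,6-trimethylbenzoyloxy)-3-oxobutan-2-yl]-6-hydroxy-4-methoxy-3-methylbenzoate F7. Neutral deallylation (Pd(PPh3)4, PhSiH3, CH2Cl2) frees 19, which closes to 20.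

## Further compounds

F1 | step 5 | (2R,3S)-1-chloro-3-methylpent-4-yn-2-ol | ClC[C@H](O)[C@@H](C)C#C
F2 | step 5 | (S)-1-chloro-3-methylpent-4-yn-2-one | ClCC(=O)[C@@H](C)C#C
F3 | step 7 | (S)-6-chloro-5,5-dimethoxy-4-methylhex-2-ynal | O=CC#C[C@H](C)C(OC)(OC)CCl
F4 | step 7 | 2-[(2S)-4-chloro-3,3-dimethoxybutan-2-yl]-6-hydroxy-4-methoxy-3-methylbenzaldehyde | COc1cc(O)c(C=O)c([C@H](C)C(OC)(OC)CCl)c1C
F5 | step 11 | prop-2-en-1-yl (S)-6-chloro-5,5-dimethoxy-4-methylhex-2-ynoate | C=CCOC(=O)C#C[C@H](C)C(OC)(OC)CCl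
F6 | step 11 | prop-2-en-1-yl 2-[(2S)-4-chloro-3-oxobutan-2-yl]-6-hydroxy-4-methoxy-3-methylbenzoate | COc1cc(O)c(C(=O)OCC=C)c([C@H](C)C(=O)CCl)c1C
F7 | step 11 | prop-2-en-1-yl 2-[(2S)-4-(2,4-dihydroxy-3,5,6-trimethylbenzoyloxy)-3-oxobutan-2-yl]-6-hydroxy-4-methoxy-3-methylbenzoate | COc1cc(O)c(C(=O)OCC=C)c([C@H](C)C(=O)COC(=O)c2c(C)c(C)c(O)c(C)c2O)c1C
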